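Remark: C2 keeps one spatial arrangement and the descriptor S (R in 10) from 8 to 16. C3 is S in 11 and R from 12 onward only because CO2Me outranks C2 in the CIP order while CH2O does not, so the structures of 8, 11 and 16 are mutually consistent and need no correction. Compound 5 is assumed to be a catalogue compound.

## Structural features

Compound 16 is a trans-2,3-disubstituted 2,3-dihydrobenzofuran: benzene ring A is fused through C3a and C7a to the five-membered ring O1–C2–C3 and carries an allyl group at C5 and a methoxy group at C7. C2 bears a 4-hydroxy-3-methoxyphenyl group (ring B) and C3 a CH2–O arm that ends in a 4-allyl-2-methoxyphenyl ring (ring C), so three differently oxygenated arenes meet around two sp3 carbons. The two stereocentres are adjacent and their substituents are trans; C2 (S) is a benzylic ether carbon para to the ring B oxygen, and C3 (R) is benzylic to ring A. The fragile groups are the two allylarenes (double-bond migration under strong base or metal hydrides, attack by electrophilic oxidants and boranes), the free guaiacyl phenol (oxidisable, and able to open C2–O1 through a quinone methide) and four aryl methyl ethers that rule out any general ether cleavage. The real difficulty is absolute control at C2 and C3 together with the trans relation, because the ring offers no handle beyond its two benzylic positions. The key step uses the fact that C3 is bonded to C3a of ring A and to exactly one exocyclic carbon, which is the pattern left when C4 of a 2-arylchroman-4-one is pushed out of the ring by a shift of the ring A carbon from C4 to C3. The stereochemical problem thereby shrinks to the single centre C2 of a flavanone, from which C3 follows.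

## Logic of the disconnections

**16 ⇒ 15.** The acyl C–O bond on the ring B oxygen is cut, a protecting-group bond. The acyl group is needed twice earlier: it makes ring B electron-poor in the oxidative step, and it keeps the ring B oxygen from competing as a nucleophile in the etherification. Nothing is gained in skeleton, but the only acidic and oxidisable group is hidden. The forward cleavage must spare two allylarenes and the C2–O1 bond, which calls for carbonate methanolysis at room temperature.

**15 ⇒ 13 + 14.** The CH2–O(aryl) bond of the arm is cut. This removes ring C as 14, a commodity phenol that already carries its allyl group, and leaves a primary alcohol. The forward step must join a β-branched primary carbinol to a phenol without free phenoxide at elevated temperature, which would attack the aryl ester, and without a discrete sulfonate, which could eliminate toward the aromatic benzofuran. A redox condensation answers both demands.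

**13 ⇒ 12.** The C5–CH2 bond of the ring A allyl group is cut. The allyl group cannot be present in the oxidative rearrangement, and it is better absent when an ester is reduced with borohydride. A bromine atom is an inert placeholder that can be introduced by a trivial para bromination at the outset. The forward coupling must be neutral and must not move the double bond into conjugation.

**12 ⇒ 11.** The primary alcohol is taken back to the methyl ester, the oxidation level at which the one-carbon arm leaves the key step. The reduction is placed directly after the rearrangement, before any alkene exists, because borohydride–ester mixtures can hydroborate terminal alkenes. The forward step must distinguish a methyl ester from a hindered aryl ester.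

**11 ⇒ 8 (key).** The C3–C3a bond is cut and the ring A carbon is reconnected to the ester carbon, which expands the five-membered ring to the chroman-4-one. Two contiguous centres become one, C2, on a heterocycle that catalysis can deliver in one enantiomer; C3 is then derived stereospecifically. The forward step demands that ring A and not ring B migrates and that every substituent tolerates trivalent iodine and strong acid. The bromine and the bulky acyl group on the ring B oxygen are therefore kept. A silyl or alkyl group would leave ring B electron-rich and prone to migrate. A sulfonate would need hot hydroxide or amide base for removal at the last step. A less hindered acyl group would not survive the steps on either side.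

**8 ⇒ 4 + 7.** The C2–C1′ bond is cut. This leaves a flat, achiral chromone and an arylboron reagent, so the only source of chirality is a catalyst. The ring B oxygen must already be acylated in 7: a free para phenoxide would open the flavanone through a quinone methide and erase C2. The forward step needs near-neutral conditions, because flavanones also racemise by base-induced ring opening.

**4 ⇒ 2 ⇒ 1.** O1–C2 and C2–C3 of the pyranone are cut, C2 coming from a formamide acetal, and then the C–Br bond. The hydroxyl group of 1 directs bromination to its only free para position, which becomes C5 of the target.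

**7 ⇒ 6 ⇒ 5.** The B–O bonds of the pinacol ester and the acyl C–O bond are cut. Compound 5 already has the boron para to the phenol, so no aryl halide borylation is needed.

## Other disconnections considered

**Alternative 1:** Both bonds at C2 are cut (C2–C3 and O1–C2), a [4+1] plan. The precursors are the sulfone A2, which is 14 with a 1-sulfonyl-2-aryloxyethyl group ortho to its hydroxyl, and the benzylic thiolanium salt A3. In the forward sense Cs2CO3 would expel sulfinate from A2 to give the ortho-quinone methide A4 and deprotonate A3 to the ylide A5. Conjugate addition would form C2–C3, and the phenoxide would then displace the sulfide (5-exo-tet) to form O1–C2 and give the silyl ether A1, one desilylation from 16.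
- In its favour: it is the most convergent plan. Ring A and ring C both come from 14 with their allyl groups in place, so no halogen placeholder and no oxidant-sensitive stage are needed.
- Against it here: neither A2 nor A3 is optically active, so A1 would be racemic unless an enantiopure sulfide or a chiral catalyst is added, and enantiocontrol with a semi-stabilised benzyl ylide on an alkyl-substituted methide is much less secure than catalytic arylation of a chromone. A4 carries a CH2OAr group on the methide carbon, so tautomerisation to a vinylphenol competes. In A2 the aryloxide is β to the sulfonyl-stabilised carbanion and could be expelled instead of the sulfinate.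
- Comparison: on step economy this alternative is better than the chosen plan. On trans selectivity it is equal, since anti betaine closure and invertive migration both lead to trans. On absolute configuration and on the predictability of the reactive intermediate it is weaker.

**Alternative 2:** Only O1–C2 is cut. The precursor is the bis-phenol A7, in which C3 already bears ring A, the CH2O–ring C arm and a 4-hydroxy-3-methoxybenzyl group. Ag2O would oxidise the guaiacyl unit to the para-quinone methide A8, and the ring A phenol would add to its exocyclic carbon (5-exo-trig) to give A6. The bromide of A6 still has to be exchanged for allyl.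
- In its favour: the closure is biomimetic and needs no aryl-migration selectivity. C2 follows from C3 by 1,2-induction toward the more stable trans ring. Ring B ends as the free phenol, so no protecting group is needed on it, and on that point the alternative is better than the chosen plan.
- Against it here: A7 holds two oxidisable phenols. Oxidation of the ring A phenol toward an ortho-quinone methide at C3 would destroy the only stereocentre, and radical coupling of the guaiacyl ring competes with methide formation. C3 must be set beforehand on an open chain with an auxiliary or an asymmetric hydrogenation. The bromide-to-allyl exchange would then run with a free phenol present.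
- Comparison: equal on trans selectivity and on the use of a bromine placeholder, better on protecting-group economy, worse on chemoselectivity of the oxidation and on total step count.

**Alternative 3:** Ring A itself is cut at C7–C7a and C3a–C4. The lactone A10 has C7a as its carbonyl carbon and C3a as its α carbon. It would be O-silylated through its enolate to the ketene acetal A11, which would add to the electron-poor 2-pyrone A12 in an inverse-demand Diels–Alder reaction. Loss of CO2 from the bridged adduct and of silanol would aromatise to A9.
- In its favour: both stereocentres rest in a trans-β,γ-disubstituted butyrolactone, for which mature asymmetric methods exist, and they never face a cationic rearrangement. The polarity of the partners matches the required regiochemistry (nucleophilic C3a to pyrone C6). Ring A substitution can be varied through the pyrone, which makes this plan better for analogue work.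
- Against it here: the methoxy group on C3 of A12 lowers the electrophilicity of the diene and sits at the terminus that must bond to the fully substituted acetal carbon, so forcing temperatures are to be expected with an allyl group on board. Ring A arrives with an ester at C5, and turning it into allyl needs reduction, activation and a vinyl coupling where the chosen plan needs one coupling. A10 requires a longer enantioselective synthesis than 8.
- Comparison: equal or slightly better on stereochemical security, cleaner in principle as a pericyclic cascade but less well supported for so substituted a pyrone, clearly worse on step economy.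

Key step: step 6

## Route

Step 1
Reactants: 1 2-hydroxy-3-methoxyacetophenone
Product: 2 1-(5-bromo-2-hydroxy-3-methoxyphenyl)ethanone
Conditions: NBS (1.05 equiv), MeCN, 0 °C to rt
Reagents that add atoms: N-bromosuccinimide, O=C1CCC(=O)N1Br
Why: Electrophilic aromatic bromination; the hydroxyl group directs to its only free para position C5, which is also meta to the acetyl group, and NBS in MeCN is mild enough to leave the acetyl methyl group alone.

Step 2
Reactants: 2 1-(5-bromo-2-hydroxy-3-methoxyphenyl)ethanone
Product: 4 6-bromo-8-methoxy-4H-chromen-4-one, via enaminone 3 (not isolated)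
Conditions: Me2NCH(OMe)2, toluene, 100 °C; then conc. HCl, CH2Cl2, 40 °C
Reagents that add atoms: N,N-dimethylformamide dimethyl acetal, COC(OC)N(C)C
Why: Enaminone route to chromones; condensation of the methyl ketone with the formamide acetal gives the vinylogous amide 3, and acid then lets the phenol oxygen add to the aminomethylene carbon (6-endo) with loss of dimethylamine, which builds O1–C2 and the C2=C3 bond.

Step 3
Reactants: 5 2-methoxy-4-(4,4,5,5-tetramethyl-1,3,2-dioxaborolan-2-yl)phenol
Product: 6 2-methoxy-4-(4,4,5,5-tetramethyl-1,3,2-dioxaborolan-2-yl)phenyl pivalate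
Conditions: PivCl, Et3N, DMAP (cat.), CH2Cl2, 0 °C to rt
Reagents that add atoms: pivaloyl chloride, CC(C)(C)C(=O)Cl
Why: DMAP-catalysed O-acylation of the phenol; the pinacol boronate is inert to acyl chloride and amine, and the bulky acyl group is chosen because it has to outlast aqueous base, strong acid and hydride.

Step 4
Reactants: 6 2-methoxy-4-(4,4,5,5-tetramethyl-1,3,2-dioxaborolan-2-yl)phenyl pivalate
Product: 7 [3-methoxy-4-(pivaloyloxy)phenyl]boronic acid
Conditions: NaIO4, NH4OAc, acetone/H2O, rt
Reagents that add atoms: water, O
Why: Oxidative deprotection of a pinacol boronate; periodate cleaves the pinacol released in the hydrolysis equilibrium and so drives 6 to the free boronic acid under buffered, near-neutral conditions that leave the aryl ester intact.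

Step 5
Reactants: 4 6-bromo-8-methoxy-4H-chromen-4-one; 7 [3-methoxy-4-(pivaloyloxy)phenyl]boronic acid (2.5 equiv)
Product: 8 (2S)-6-bromo-8-methoxy-2-[3-methoxy-4-(pivaloyloxy)phenyl]chroman-4-one
Conditions: [RhCl(C2H4)2]2 (2.5 mol%), (1S,4S)-2,5-diphenylbicyclo[2.2.2]octa-2,5-diene (5.5 mol%), aq KOH (10 mol%), toluene/H2O, 40 °C
Reagents that add atoms: none
Why: Hayashi–Miyaura asymmetric 1,4-addition; the aryl–rhodium species formed by transmetalation adds across C2=C3 of the chromone held on the chiral diene, and protonation of the oxa-π-allyl rhodium releases the ketone, so the diene selects the enone face and sets C2 as S (the (S,S) ligand is expected to do so by analogy with six-membered cyclic enones, and its antipode is taken if a trial shows the opposite sense). Monovalent rhodium does not insert into the aryl bromide, and the nearly base-free two-phase medium spares the pivalate and the ring-opening-prone flavanone.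

Step 6
Reactants: 8 (2S)-6-bromo-8-methoxy-2-[3-methoxy-4-(pivaloyloxy)phenyl]chroman-4-one
Product: 11 methyl (2S,3S)-5-bromo-7-methoxy-2-[3-methoxy-4-(pivaloyloxy)phenyl]-2,3-dihydrobenzofuran-3-carboxylate (trans), via enol ether 9 (not isolated), via iodane 10 (not isolated)
Conditions: PhI(OAc)2 (1.2 equiv), conc. H2SO4 (0.5 equiv), HC(OMe)3, rt
Reagents that add atoms: trimethyl orthoformate, COC(OC)OC
Why: This is the known oxidative ring contraction of flavanones by trivalent iodine in orthoformate, the cyclic counterpart of the oxidative 1,2-aryl shift that turns aryl ketones into arylacetic esters. Acid and HC(OMe)3 convert ketone 8 into enol ether 9; the electrophilic iodine reagent adds to C3 of 9 on the face away from the C2 aryl group and methanol closes the ketal, giving 10 with an equatorial C3–I bond antiperiplanar to the C4–C4a ring bond. The ketal oxygens then push C4a from C4 to C3 as iodobenzene leaves, so C3–C3a forms with inversion at C3 and C4 ends as a dimethoxycarbenium ion that is demethylated to the methyl ester. The five-membered ring arises by contraction of the six-membered ring through a bridged arenium transition structure, not by an exo or endo cyclisation. C2 is not touched and stays S; C3 is set by anti iodination followed by invertive migration, which puts CO2Me trans to the C2 aryl group (3S), and the epimerisable ester can only drift toward the same, more stable trans isomer. The step needs ring A to migrate in preference to ring B, to loss of the C2 hydrogen (flavone) and to methanolysis at C3. The ether oxygen ortho to C4a makes ring A the better migrating group, the pivalate makes ring B electron-poor and leaves its C2–aryl bond out of alignment with the equatorial C3–I bond, and bromine stands in for the allyl group that the oxidant would attack.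

Step 7
Reactants: 11 methyl (2S,3S)-5-bromo-7-methoxy-2-[3-methoxy-4-(pivaloyloxy)phenyl]-2,3-dihydrobenzofuran-3-carboxylate
Product: 12 4-[(2S,3R)-5-bromo-3-(hydroxymethyl)-7-methoxy-2,3-dihydrobenzofuran-2-yl]-2-methoxyphenyl pivalate
Conditions: LiBH4 (1.5 equiv), THF, 0 °C
Reagents that add atoms: none
Why: Chemoselective LiBH4 reduction of an ester; the methyl ester is expected to react faster than the tert-butyl-shielded aryl pivalate at 0 °C, the aryl bromide is inert, and no alkene is yet present that the borohydride–ester mixture could hydroborate. No bond at C3 is broken; its descriptor becomes R only through the change in CIP order.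

Step 8
Reactants: 12 4-[(2S,3R)-5-bromo-3-(hydroxymethyl)-7-methoxy-2,3-dihydrobenzofuran-2-yl]-2-methoxyphenyl pivalate
Product: 13 4-[(2S,3R)-5-allyl-3-(hydroxymethyl)-7-methoxy-2,3-dihydrobenzofuran-2-yl]-2-methoxyphenyl pivalate
Conditions: allylSnBu3 (1.5 equiv), Pd(PPh3)4 (5 mol%), toluene, 100 °C
Reagents that add atoms: allyltributylstannane, C=CC[Sn](CCCC)(CCCC)CCCC
Why: Stille coupling; zerovalent palladium inserts into the C5–Br bond, the allyl group is transferred from tin and reductive elimination forms the aryl–CH2 bond under neutral conditions that tolerate the free alcohol and the pivalate and leave both stereocentres alone.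

Step 9
Reactants: 13 4-[(2S,3R)-5-allyl-3-(hydroxymethyl)-7-methoxy-2,3-dihydrobenzofuran-2-yl]-2-methoxyphenyl pivalate; 14 eugenol (4-allyl-2-methoxyphenol, 1.5 equiv)
Product: 15 4-[(2S,3R)-5-allyl-3-[(4-allyl-2-methoxyphenoxy)methyl]-7-methoxy-2,3-dihydrobenzofuran-2-yl]-2-methoxyphenyl pivalate
Conditions: PPh3, DIAD, THF, 0 °C to rt
Reagents that add atoms: none
Why: Mitsunobu etherification; the primary alcohol is activated as its alkoxyphosphonium ion and displaced by the phenoxide of 14 (pKa about 10) at a CH2 carbon, so no stereocentre is involved and no free phenoxide accumulates that could attack the aryl ester. The pivalate prevents the ring B oxygen from competing as the nucleophile.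

Step 10
Reactants: 15 4-[(2S,3R)-5-allyl-3-[(4-allyl-2-methoxyphenoxy)methyl]-7-methoxy-2,3-dihydrobenzofuran-2-yl]-2-methoxyphenyl pivalate
Product: 16 4-[(2S,3R)-5-allyl-3-[(4-allyl-2-methoxyphenoxy)methyl]-7-methoxy-2,3-dihydrobenzofuran-2-yl]-2-methoxyphenol
Conditions: K2CO3, MeOH/THF, rt
Reagents that add atoms: none
Why: Base-catalysed methanolysis of an aryl ester; phenoxide is a good leaving group, so carbonate at room temperature should suffice, which is too mild to move the allyl double bonds or to open the C2–O1 bond.

## Compound list

1 | 2-hydroxy-3-methoxyacetophenone | CC(=O)c1cccc(OC)c1O | starting material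
2 | 1-(5-bromo-2-hydroxy-3-methoxyphenyl)ethanone | CC(=O)c1cc(Br)cc(OC)c1O | intermediate
3 | (E)-1-(5-bromo-2-hydroxy-3-methoxyphenyl)-3-(dimethylamino)prop-2-en-1-one | CN(C)/C=C/C(=O)c1cc(Br)cc(OC)c1O | intermediate
4 | 6-bromo-8-methoxy-4H-chromen-4-one | O=c1ccoc2c(OC)cc(Br)cc12 | intermediate
5 | 2-methoxy-4-(4,4,5,5-tetramethyl-1,3,2-dioxaborolan-2-yl)phenol | COc1cc(B2OC(C)(C)C(C)(C)O2)ccc1O | starting material
6 | 2-methoxy-4-(4,4,5,5-tetramethyl-1,3,2-dioxaborolan-2-yl)phenyl pivalate | COc1cc(B2OC(C)(C)C(C)(C)O2)ccc1OC(=O)C(C)(C)C | intermediate
7 | [3-methoxy-4-(pivaloyloxy)phenyl]boronic acid | COc1cc(B(O)O)ccc1OC(=O)C(C)(C)C | intermediate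
8 | (2S)-6-bromo-8-methoxy-2-[3-methoxy-4-(pivaloyloxy)phenyl]chroman-4-one | O=C1C[C@@H](c2ccc(OC(=O)C(C)(C)C)c(OC)c2)Oc2c(OC)cc(Br)cc21 | intermediate
9 | (2S)-6-bromo-4,8-dimethoxy-2-[3-methoxy-4-(pivaloyloxy)phenyl]-2H-chromene | COC1=C[C@@H](c2ccc(OC(=O)C(C)(C)C)c(OC)c2)Oc2c(OC)cc(Br)cc21 | intermediate
10 | (2R,3R)-3-[acetoxy(phenyl)-λ3-iodanyl]-6-bromo-4,4,8-trimethoxy-2-[3-methoxy-4-(pivaloyloxy)phenyl]chromane (iodine trans to the C2 aryl group) | COC1(OC)[C@H](I(OC(C)=O)c2ccccc2)[C@@H](c2ccc(OC(=O)C(C)(C)C)c(OC)c2)Oc2c(OC)cc(Br)cc21 | intermediate
11 | methyl (2S,3S)-5-bromo-7-methoxy-2-[3-methoxy-4-(pivaloyloxy)phenyl]-2,3-dihydrobenzofuran-3-carboxylate (trans) | COC(=O)[C@H]1c2cc(Br)cc(OC)c2O[C@@H]1c1ccc(OC(=O)C(C)(C)C)c(OC)c1 | intermediate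
12 | 4-[(2S,3R)-5-bromo-3-(hydroxymethyl)-7-methoxy-2,3-dihydrobenzofuran-2-yl]-2-methoxyphenyl pivalate | OC[C@H]1c2cc(Br)cc(OC)c2O[C@@H]1c1ccc(OC(=O)C(C)(C)C)c(OC)c1 | intermediate
13 | 4-[(2S,3R)-5-allyl-3-(hydroxymethyl)-7-methoxy-2,3-dihydrobenzofuran-2-yl]-2-methoxyphenyl pivalate | OC[C@H]1c2cc(CC=C)cc(OC)c2O[C@@H]1c1ccc(OC(=O)C(C)(C)C)c(OC)c1 | intermediate
14 | eugenol (4-allyl-2-methoxyphenol) | C=CCc1ccc(O)c(OC)c1 | starting material
15 | 4-[(2S,3R)-5-allyl-3-[(4-allyl-2-methoxyphenoxy)methyl]-7-methoxy-2,3-dihydrobenzofuran-2-yl]-2-methoxyphenyl pivalate | C=CCc1ccc(OC[C@H]2c3cc(CC=C)cc(OC)c3O[C@@H]2c2ccc(OC(=O)C(C)(C)C)c(OC)c2)c(OC)c1 | intermediate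
16 | 4-[(2S,3R)-5-allyl-3-[(4-allyl-2-methoxyphenoxy)methyl]-7-methoxy-2,3-dihydrobenzofuran-2-yl]-2-methoxyphenol | C=CCc1ccc(OC[C@H]2c3cc(CC=C)cc(OC)c3O[C@@H]2c2ccc(O)c(OC)c2)c(OC)c1 | target

## Step count and least certain steps

Total step count: 10. Longest linear sequence: 8 (steps 1, 2, 5, 6, 7, 8, 9, 10; the branch through steps 3 and 4 is equally long).

**Step 6 (key step).** The most likely failure is diversion of the C3 iodane into other channels: shift of ring B from C2 (ring A being slowed somewhat by the meta bromine), loss of the C2 hydrogen with dehydrogenation to the flavone, or methanolysis at C3. Incomplete trans selectivity is a lesser risk. The fallback sets out from 8 and returns at 11; it forms the same C3–C3a bond by a Wolff ring contraction instead of an oxidation. Compound 8 would be converted by detrifluoroacetylative diazo transfer (LiN(SiMe3)2, CF3CO2CH2CF3, THF, −78 °C; then MsN3, Et3N, MeCN) into (2R)-6-bromo-3-diazo-8-methoxy-2-[3-methoxy-4-(pivaloyloxy)phenyl]chroman-4-one F1. The arrangement at C2 is unchanged; the descriptor changes because the diazo carbon outranks the aryl group. Irradiation at 365 nm in MeOH should expel nitrogen, shift C4a to C3 and trap the ketene as the methyl ester. The cis epimer formed alongside, methyl (2S,3R)-5-bromo-7-methoxy-2-[3-methoxy-4-(pivaloyloxy)phenyl]-2,3-dihydrobenzofuran-3-carboxylate F2, would be equilibrated to 11 with catalytic DBU in toluene.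

**Step 7.** The most likely failure is loss of the protecting group through hydride attack on the aryl pivalate, which is more electrophilic than an alkyl ester although more hindered. The fallback sets out from 11 and returns at 12. Exhaustive reduction with LiAlH4 (THF, 0 °C) would give 4-[(2S,3R)-5-bromo-3-(hydroxymethyl)-7-methoxy-2,3-dihydrobenzofuran-2-yl]-2-methoxyphenol F3. Phenoxide-selective acylation under two-phase conditions (PivCl, aq NaOH, CH2Cl2, Bu4NHSO4, 0 °C) should then restore the pivalate without touching the primary alcohol.

**Step 5.** The most likely failure is insufficient face selectivity with this hindered, oxygenated pair, made worse by base-induced ring opening and reclosure of the flavanone and by protodeboronation of the electron-rich boronic acid. The fallback sets out from 8 of insufficient enantiomeric purity and returns at 8; it is a kinetic resolution by Noyori-type asymmetric transfer hydrogenation (RuCl(p-cymene)(TsDPEN) of the antipode matched to the 2R ketone, HCO2H/Et3N, EtOAc, rt). This should reduce the unwanted enantiomer to 4-[(2R,4R)-6-bromo-4-hydroxy-8-methoxychroman-2-yl]-2-methoxyphenyl pivalate F4 and leave (2S)-8, which is separable by chromatography.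

**Step 8.** The most likely failure is migration of the new double bond into conjugation with ring A through palladium hydride species at the temperature needed for the slow oxidative addition into an electron-rich aryl bromide, together with reductive loss of bromine. The fallback sets out from 12 and returns at 13; it reverses the polarity of the coupling. Miyaura borylation (B2pin2, PdCl2(dppf), KOAc, dioxane, 85 °C) would give 4-[(2S,3R)-3-(hydroxymethyl)-7-methoxy-5-(4,4,5,5-tetramethyl-1,3,2-dioxaborolan-2-yl)-2,3-dihydrobenzofuran-2-yl]-2-methoxyphenyl pivalate F5, with no alkene present during the difficult oxidative addition. Coupling with allyl bromide (Pd(PPh3)4, CsF, THF, 50 °C) should then proceed at low temperature, because oxidative addition to the allyl halide is fast.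

## Further compounds

F1 | step 6 | (2R)-6-bromo-3-diazo-8-methoxy-2-[3-methoxy-4-(pivaloyloxy)phenyl]chroman-4-one | O=C1C(=[N+]=[N-])[C@@H](c2ccc(OC(=O)C(C)(C)C)c(OC)c2)Oc2c(OC)cc(Br)cc21
F2 | step 6 | methyl (2S,3R)-5-bromo-7-methoxy-2-[3-methoxy-4-(pivaloyloxy)phenyl]-2,3-dihydrobenzofuran-3-carboxylate (cis) | COC(=O)[C@@H]1c2cc(Br)cc(OC)c2O[C@@H]1c1ccc(OC(=O)C(C)(C)C)c(OC)c1
F3 | step 7 | 4-[(2S,3R)-5-bromo-3-(hydroxymethyl)-7-methoxy-2,3-dihydrobenzofuran-2-yl]-2-methoxyphenol | OC[C@H]1c2cc(Br)cc(OC)c2O[C@@H]1c1ccc(O)c(OC)c1
F4 | step 5 | 4-[(2R,4R)-6-bromo-4-hydroxy-8-methoxychroman-2-yl]-2-methoxyphenyl pivalate (cis) | O[C@@H]1C[C@H](c2ccc(OC(=O)C(C)(C)C)c(OC)c2)Oc2c(OC)cc(Br)cc21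
F5 | step 8 | 4-[(2S,3R)-3-(hydroxymethyl)-7-methoxy-5-(4,4,5,5-tetramethyl-1,3,2-dioxaborolan-2-yl)-2,3-dihydrobenzofuran-2-yl]-2-methoxyphenyl pivalate | OC[C@H]1c2cc(B3OC(C)(C)C(C)(C)O3)cc(OC)c2O[C@@H]1c1ccc(OC(=O)C(C)(C)C)c(OC)c1
A1 | alternative 1 | (2S,3R)-5-allyl-3-[(4-allyl-2-methoxyphenoxy)methyl]-7-methoxy-2-(3-methoxy-4-triisopropylsilyloxyphenyl)-2,3-dihydrobenzofuran | C=CCc1ccc(OC[C@H]2c3cc(CC=C)cc(OC)c3O[C@@H]2c2ccc(O[Si](C(C)C)(C(C)C)C(C)C)c(OC)c2)c(OC)c1
A2 | alternative 1 | 4-allyl-2-[2-(4-allyl-2-methoxyphenoxy)-1-(4-methylphenylsulfonyl)ethyl]-6-methoxyphenol (racemic) | C=CCc1ccc(OCC(c2cc(CC=C)cc(OC)c2O)S(=O)(=O)c2ccc(C)cc2)c(OC)c1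
A3 | alternative 1 | 1-[(3-methoxy-4-triisopropylsilyloxyphenyl)methyl]thiolan-1-ium bromide | COc1cc(C[S+]2CCCC2)ccc1O[Si](C(C)C)(C(C)C)C(C)C.[Br-]
A4 | alternative 1 | 4-allyl-6-[2-(4-allyl-2-methoxyphenoxy)ethylidene]-2-methoxycyclohexa-2,4-dien-1-one | C=CCC1=CC(=CCOc2ccc(CC=C)cc2OC)C(=O)C(OC)=C1
A5 | alternative 1 | thiolan-1-ium-1-yl(3-methoxy-4-triisopropylsilyloxyphenyl)methanide | COc1cc([CH-][S+]2CCCC2)ccc1O[Si](C(C)C)(C(C)C)C(C)C
A6 | alternative 2 | (2S,3R)-3-[(4-allyl-2-methoxyphenoxy)methyl]-5-bromo-2-(4-hydroxy-3-methoxyphenyl)-7-methoxy-2,3-dihydrobenzofuran | C=CCc1ccc(OC[C@H]2c3cc(Br)cc(OC)c3O[C@@H]2c2ccc(O)c(OC)c2)c(OC)c1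
A7 | alternative 2 | 4-bromo-2-[(2R)-1-(4-allyl-2-methoxyphenoxy)-3-(4-hydroxy-3-methoxyphenyl)propan-2-yl]-6-methoxyphenol | C=CCc1ccc(OC[C@H](Cc2ccc(O)c(OC)c2)c2cc(Br)cc(OC)c2O)c(OC)c1
A8 | alternative 2 | 4-[(2R)-3-(4-allyl-2-methoxyphenoxy)-2-(5-bromo-2-hydroxy-3-methoxyphenyl)propylidene]-2-methoxycyclohexa-2,5-dien-1-one | C=CCc1ccc(OC[C@H](C=C2C=CC(=O)C(OC)=C2)c2cc(Br)cc(OC)c2O)c(OC)c1
A9 | alternative 3 | methyl (2S,3R)-3-[(4-allyl-2-methoxyphenoxy)methyl]-2-[4-(tert-butyldimethylsilyloxy)-3-methoxyphenyl]-7-methoxy-2,3-dihydrobenzofuran-5-carboxylate | C=CCc1ccc(OC[C@H]2c3cc(C(=O)OC)cc(OC)c3O[C@@H]2c2ccc(O[Si](C)(C)C(C)(C)C)c(OC)c2)c(OC)c1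
A10 | alternative 3 | (4R,5S)-4-[(4-allyl-2-methoxyphenoxy)methyl]-5-[4-(tert-butyldimethylsilyloxy)-3-methoxyphenyl]oxolan-2-one | C=CCc1ccc(OC[C@H]2CC(=O)O[C@@H]2c2ccc(O[Si](C)(C)C(C)(C)C)c(OC)c2)c(OC)c1
A11 | alternative 3 | tert-butyl-[4-[(2S,3R)-3-[(4-allyl-2-methoxyphenoxy)methyl]-5-(trimethylsilyloxy)-2,3-dihydrofuran-2-yl]-2-methoxyphenoxy]dimethylsilane | C=CCc1ccc(OC[C@H]2C=C(O[Si](C)(C)C)O[C@@H]2c2ccc(O[Si](C)(C)C(C)(C)C)c(OC)c2)c(OC)c1
A12 | alternative 3 | methyl 5-methoxy-6-oxo-6H-pyran-3-carboxylate | COC(=O)C1=COC(=O)C(OC)=C1
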